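**Retrosynthetic overview**

- The C12–C16 enoate arm and the C18 acetate are removed first. This leads back to a ring-A/B ester with CO2Me (C11) on C9 and a TBDPS ether at C18; the arm is rebuilt by propargylation of the C11 triflate and Zr-catalysed carboalumination/ClCO2Me.
- Feature used: ring B carries the diene C6=C7–C8=C17 between the ring-fusion carbon C5 and C9. This is what a vinylallene C5=C6–C7=C8=C17 leaves after [4+2] addition across a C9=C10 alkene, so C5–C10 and C8–C9 are cut to give an acyclic vinylallene (E)-enoate.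
- Rings A and B are therefore formed together in one step; no ring exists before it.
- The vinylallene comes from an (E)-vinyl iodide (Sonogashira coupling with propargyl alcohol, then reductive transposition to the allene); the (E)-enoate comes from a terminal alkyne by carboalumination.
- The quaternary C4 comes from a Sharpless epoxide of (E)-3-methyloct-2-en-7-yn-1-ol by an aluminium-promoted 1,2-shift of the silyloxymethyl group; the enynol comes from hepta-1,6-diyne.

Key step: step 9

Remark on the chemistry: atom labels C1–C20 follow labdane numbering. The SMILES is read as the ent-labdane (4S,5S,9R,10S) with the oxygenated C18 trans to the C10 methyl. Aluminium and lithium intermediates are written as monomers.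

**Route**

Step 1
Reactants: 1 hepta-1,6-diyne (3 equiv)
Product: 4 (E)-3-methyloct-2-en-7-yn-1-ol, via alkenyldimethylalane 2 (not isolated), via lithium alkenylalanate 3 (not isolated)
Conditions: Me3Al (1 equiv), Cp2ZrCl2 (0.2 equiv), CH2Cl2, 0 °C → rt; evaporate (excess 1 recovered); n-BuLi, hexane/THF, −78 → 0 °C; (CH2O)n, rt; aq. HCl
Reagents that add atoms: trimethylaluminium, C[Al](C)C; formaldehyde (as paraformaldehyde), C=O
Why: Zr-catalysed carboalumination (Negishi) adds CH3 and Al syn across one terminal alkyne with CH3 on the internal carbon, and the alanate formed with n-BuLi transfers the alkenyl group to formaldehyde with retention, so the (E)-trisubstituted allylic alcohol should result while the excess of diyne keeps the second alkyne free.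

Step 2
Reactants: 4 (E)-3-methyloct-2-en-7-yn-1-ol
Product: 5 [(2R,3R)-3-methyl-3-(pent-4-yn-1-yl)oxiran-2-yl]methanol
Conditions: Ti(OiPr)4 (10 mol%), D-(−)-diethyl tartrate (12 mol%), t-BuOOH (2 equiv), 4 Å MS, CH2Cl2, −20 °C
Reagents that add atoms: tert-butyl hydroperoxide, CC(C)(C)OO
Why: Sharpless asymmetric epoxidation acts only on the allylic alcohol alkene, and D-(−)-tartrate should give the (2R,3R)-epoxide from an (E)-3-methylallylic alcohol (geraniol-type), which sets the stereocentre that becomes C4.

Step 3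
Reactants: 5 [(2R,3R)-3-methyl-3-(pent-4-yn-1-yl)oxiran-2-yl]methanol
Product: 6 tert-butyl{[(2R,3R)-3-methyl-3-(pent-4-yn-1-yl)oxiran-2-yl]methoxy}diphenylsilane
Conditions: TBDPSCl, imidazole, DMF, rt
Reagents that add atoms: tert-butylchlorodiphenylsilane, CC(C)(C)[Si](Cl)(c1ccccc1)c1ccccc1
Why: Standard silylation of the primary alcohol; the bulky TBDPS group is needed for the migration in step 4, for the facial bias in step 9, and it survives until step 15.

Step 4
Reactants: 6 tert-butyl{[(2R,3R)-3-methyl-3-(pent-4-yn-1-yl)oxiran-2-yl]methoxy}diphenylsilane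
Product: 7 (R)-2-[(tert-butyldiphenylsilyloxy)methyl]-2-methylhept-6-ynal
Conditions: MeAl(OAr)2 (Ar = 4-bromo-2,6-di-tert-butylphenyl; 2 equiv, made from Me3Al + 2 ArOH, CH2Cl2, rt); then 6, CH2Cl2, −78 → −40 °C; aq. HCl
Reagents that add atoms: none
Why: Organoaluminium-promoted rearrangement of an epoxy silyl ether (semipinacol-type 1,2-shift): the bulky Lewis acid opens the epoxide at the tertiary carbon and the silyloxymethyl group migrates anti to the departing oxygen, so that carbon becomes the quaternary C4 with inversion and the former C2 becomes the C5 aldehyde.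

Step 5
Reactants: 7 (R)-2-[(tert-butyldiphenylsilyloxy)methyl]-2-methylhept-6-ynal
Product: 8 (3S,1E)-1-iodo-3-methyl-3-[(tert-butyldiphenylsilyloxy)methyl]oct-1-en-7-yne
Conditions: CrCl2 (6 equiv), CHI3 (2 equiv), THF, 0 °C → rt
Reagents that add atoms: iodoform, IC(I)I
Why: Takai olefination: the geminal dichromium species formed from CHI3 and divalent chromium adds to the hindered aldehyde and eliminates to the (E)-vinyl iodide (C5=C6), leaving the terminal alkyne and the silyl ether untouched.

Step 6
Reactants: 8 (3S,1E)-1-iodo-3-methyl-3-[(tert-butyldiphenylsilyloxy)methyl]oct-1-en-7-yne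
Product: 10 methyl (2E,7S,8E)-9-iodo-3,7-dimethyl-7-[(tert-butyldiphenylsilyloxy)methyl]nona-2,8-dienoate, via alkenyldimethylalane 9 (not isolated)
Conditions: Me3Al (3 equiv), Cp2ZrCl2 (0.3 equiv), CH2Cl2, 0 °C → rt; then ClCO2Me, 0 °C → rt; cold aq. HCl
Reagents that add atoms: trimethylaluminium, C[Al](C)C; methyl chloroformate, COC(Cl)=O
Why: Zr-catalysed syn-carboalumination of the terminal alkyne and acylation of the alkenylalane with retention give the (E)-3-methyl-2-enoate (C10 methyl cis to the C11 ester); vinyl iodides and silyl ethers are inert to these reagents.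

Step 7
Reactants: 10 methyl (2E,7S,8E)-9-iodo-3,7-dimethyl-7-[(tert-butyldiphenylsilyloxy)methyl]nona-2,8-dienoate; 11 prop-2-yn-1-ol
Product: 12 methyl (2E,7S,8E)-12-hydroxy-3,7-dimethyl-7-[(tert-butyldiphenylsilyloxy)methyl]dodeca-2,8-dien-10-ynoate
Conditions: PdCl2(PPh3)2 (3 mol%), CuI (6 mol%), Et3N, THF, rt
Reagents that add atoms: none
Why: Sonogashira coupling of the (E)-vinyl iodide with the terminal alkyne proceeds with retention of alkene geometry under mild amine conditions that the enoate tolerates.

Step 8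
Reactants: 12 methyl (2E,7S,8E)-12-hydroxy-3,7-dimethyl-7-[(tert-butyldiphenylsilyloxy)methyl]dodeca-2,8-dien-10-ynoate
Product: 15 methyl (2E,7S,8E)-3,7-dimethyl-7-[(tert-butyldiphenylsilyloxy)methyl]dodeca-2,8,10,11-tetraenoate, via sulfonylhydrazine adduct 13 (not isolated), via propargylic diazene 14 (not isolated)
Conditions: PPh3, DEAD, THF, −15 °C; then 2-nitrobenzenesulfonylhydrazide, −15 °C → rt
Reagents that add atoms: none
Why: Mitsunobu displacement of the propargylic alcohol by the sulfonylhydrazide, loss of sulfinic acid to the monoalkyl diazene and retro-ene expulsion of N2 deliver hydrogen to the distal alkyne carbon, so the terminal vinylallene C17=C8=C7–C6=C5 is formed at or below room temperature.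

Step 9
Reactants: 15 methyl (2E,7S,8E)-3,7-dimethyl-7-[(tert-butyldiphenylsilyloxy)methyl]dodeca-2,8,10,11-tetraenoate
Product: 16 methyl 18-(tert-butyldiphenylsilyloxy)-12,13,14,15,16-pentanor-ent-labda-6,8(17)-dien-11-oate (trans-decalin; 4-CH3, 10-CH3 and the C9 ester on the α face; 4-CH2OSi, H-5 and H-9 on the β face)
Conditions: PhMe (0.01 M), BHT (0.1 equiv), sealed tube, 120 °C
Reagents that add atoms: none
Why: A thermal, concerted and suprafacial [4+2] cycloaddition in which the s-cis vinylallene C5=C6–C7=C8 adds across the tethered enoate C9=C10, forming C5–C10 and C8–C9 and leaving the cumulated C8=C17 bond as the exocyclic methylene; the closest known reaction type is the thermal intramolecular Diels–Alder reaction of vinylallenes with tethered electron-poor alkenes (type 1, four-atom tether). Ring B closes as the six-membered cycloaddition ring itself (C5–C6–C7–C8–C9–C10), and ring A closes through the same C5–C10 bond as the C1–C2–C3–C4 tether folds into a chair, helped by the gem-disubstituted C4. C9 and C10 are set relative to each other by the (E)-enoate geometry (10-CH3 cis to C11), and C5 relative to C10 by the transition state with the ester endo and the tether anti (trans-fusion), which should be favoured because an exo ester would meet the C17 hydrogen that the allene projects onto the reacting face. The absolute sense of all three new centres comes from C4, whose silyloxymethyl group should take the equatorial site and whose methyl the axial site of the chair, syn to the 10-CH3. The step needs trans- over cis-fusion and one diene face relative to C4; it relies on the (E,E) geometry, the bulky TBDPS-oxymethyl group and the unhindered sp terminus C8. C4 carries no hydrogen, so the [1,5]-hydrogen shift open to vinylallenes is excluded, and high dilution with BHT should suppress intermolecular dimerisation.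

Step 10
Reactants: 16 methyl 18-(tert-butyldiphenylsilyloxy)-12,13,14,15,16-pentanor-ent-labda-6,8(17)-dien-11-oate
Product: 17 18-(tert-butyldiphenylsilyloxy)-12,13,14,15,16-pentanor-ent-labda-6,8(17)-dien-11-ol
Conditions: i-Bu2AlH (2.5 equiv), CH2Cl2, −78 → 0 °C; aq. KNaC4H4O6
Reagents that add atoms: none
Why: Hydride reduction of the ester to the primary alcohol without base, so the C9 hydrogen (alpha to the ester and allylic) should not epimerise and the diene should not move into conjugation.

Step 11
Reactants: 17 18-(tert-butyldiphenylsilyloxy)-12,13,14,15,16-pentanor-ent-labda-6,8(17)-dien-11-ol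
Product: 18 18-(tert-butyldiphenylsilyloxy)-12,13,14,15,16-pentanor-ent-labda-6,8(17)-dien-11-yl trifluoromethanesulfonate
Conditions: Tf2O, pyridine, CH2Cl2, −78 → −30 °C (used crude at once)
Reagents that add atoms: trifluoromethanesulfonic anhydride, O=S(=O)(OS(=O)(=O)C(F)(F)F)C(F)(F)F
Why: Buffered triflation of the primary alcohol gives a leaving group reactive enough for SN2 at the β-branched C11 at low temperature.

Step 12
Reactants: 18 18-(tert-butyldiphenylsilyloxy)-12,13,14,15,16-pentanor-ent-labda-6,8(17)-dien-11-yl trifluoromethanesulfonate; 19 1-(trimethylsilyl)propyne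
Product: 21 18-(tert-butyldiphenylsilyloxy)-14-(trimethylsilyl)-15,16-dinor-ent-labda-6,8(17)-dien-13-yne, via 3-lithio-1-(trimethylsilyl)propyne 20 (not isolated)
Conditions: 19, n-BuLi, THF, −78 → −20 °C; then 18, THF, −78 → −20 °C
Reagents that add atoms: none
Why: SN2 alkylation of the propargylic lithium reagent (the silyl group blocks the alkyne terminus and directs attack through the CH2 carbon) by the primary triflate forms C11–C12 without touching the stereocentres.

Step 13
Reactants: 21 18-(tert-butyldiphenylsilyloxy)-14-(trimethylsilyl)-15,16-dinor-ent-labda-6,8(17)-dien-13-yne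
Product: 22 18-(tert-butyldiphenylsilyloxy)-15,16-dinor-ent-labda-6,8(17)-dien-13-yne
Conditions: K2CO3, MeOH, rt
Reagents that add atoms: none
Why: Methanolysis of the alkynyl C–Si bond is selective over the hindered TBDPS ether.

Step 14
Reactants: 22 18-(tert-butyldiphenylsilyloxy)-15,16-dinor-ent-labda-6,8(17)-dien-13-yne
Product: 24 methyl (13E)-18-(tert-butyldiphenylsilyloxy)-ent-labda-6,8(17),13-trien-15-oate, via alkenyldimethylalane 23 (not isolated)
Conditions: Me3Al (3 equiv), Cp2ZrCl2 (0.3 equiv), CH2Cl2, 0 °C → rt; then ClCO2Me, 0 °C → rt; cold aq. HCl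
Reagents that add atoms: trimethylaluminium, C[Al](C)C; methyl chloroformate, COC(Cl)=O
Why: Zr-catalysed syn-carboalumination of the terminal alkyne and trapping with ClCO2Me give the (13E)-3-methyl-2-enoate; the alkyne should react far faster than the 1,1-disubstituted alkene of the diene.

Step 15
Reactants: 24 methyl (13E)-18-(tert-butyldiphenylsilyloxy)-ent-labda-6,8(17),13-trien-15-oate
Product: 25 methyl (13E)-18-hydroxy-ent-labda-6,8(17),13-trien-15-oate
Conditions: Bu4NF, THF, rt → 40 °C; aq. NH4Cl
Reagents that add atoms: none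
Why: Fluoride cleavage of the silyl ether; the methyl ester and the diene are stable to Bu4NF.

Step 16
Reactants: 25 methyl (13E)-18-hydroxy-ent-labda-6,8(17),13-trien-15-oate
Product: 26 methyl (13E)-18-acetoxy-ent-labda-6,8(17),13-trien-15-oate, (4S,5S,9R,10S), the target
Conditions: Ac2O, pyridine, DMAP (cat.), CH2Cl2, rt
Reagents that add atoms: acetic anhydride, CC(=O)OC(C)=O
Why: DMAP-catalysed acetylation of the primary alcohol under non-acidic conditions that leave the acid-sensitive 6,8(17)-diene intact.

**Compound list**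

1 | hepta-1,6-diyne | C#CCCCC#C | starting material
2 | (E)-dimethyl(2-methylhept-1-en-6-yn-1-yl)alane | C#CCCC/C(C)=C/[Al](C)C | intermediate (not isolated)
3 | lithium (E)-butyldimethyl(2-methylhept-1-en-6-yn-1-yl)alanate | [Li+].CCCC[Al-](C)(C)/C=C(\C)CCCC#C | intermediate (not isolated)
4 | (E)-3-methyloct-2-en-7-yn-1-ol | C#CCCC/C(C)=C/CO | intermediate
5 | [(2R,3R)-3-methyl-3-(pent-4-yn-1-yl)oxiran-2-yl]methanol | OC[C@H]1O[C@]1(C)CCCC#C | intermediate
6 | tert-butyl{[(2R,3R)-3-methyl-3-(pent-4-yn-1-yl)oxiran-2-yl]methoxy}diphenylsilane | CC(C)(C)[Si](OC[C@H]1O[C@]1(C)CCCC#C)(c1ccccc1)c1ccccc1 | intermediate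
7 | (R)-2-[(tert-butyldiphenylsilyloxy)methyl]-2-methylhept-6-ynal | O=C[C@@](C)(CO[Si](c1ccccc1)(c1ccccc1)C(C)(C)C)CCCC#C | intermediate
8 | (3S,1E)-1-iodo-3-methyl-3-[(tert-butyldiphenylsilyloxy)methyl]oct-1-en-7-yne | I/C=C/[C@@](C)(CO[Si](c1ccccc1)(c1ccccc1)C(C)(C)C)CCCC#C | intermediate
9 | alkenyldimethylalane from 8 (Al on C9, CH3 on C10, E) | I/C=C/[C@@](C)(CO[Si](c1ccccc1)(c1ccccc1)C(C)(C)C)CCC/C(C)=C/[Al](C)C | intermediate (not isolated)
10 | methyl (2E,7S,8E)-9-iodo-3,7-dimethyl-7-[(tert-butyldiphenylsilyloxy)methyl]nona-2,8-dienoate | I/C=C/[C@@](C)(CO[Si](c1ccccc1)(c1ccccc1)C(C)(C)C)CCC/C(C)=C/C(=O)OC | intermediate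
11 | prop-2-yn-1-ol | C#CCO | starting material
12 | methyl (2E,7S,8E)-12-hydroxy-3,7-dimethyl-7-[(tert-butyldiphenylsilyloxy)methyl]dodeca-2,8-dien-10-ynoate | OCC#C/C=C/[C@@](C)(CO[Si](c1ccccc1)(c1ccccc1)C(C)(C)C)CCC/C(C)=C/C(=O)OC | intermediate
13 | N-propargylic N-(2-nitrobenzenesulfonyl)hydrazine from 12 | NN(CC#C/C=C/[C@@](C)(CO[Si](c1ccccc1)(c1ccccc1)C(C)(C)C)CCC/C(C)=C/C(=O)OC)S(=O)(=O)c1ccccc1[N+](=O)[O-] | intermediate (not isolated)
14 | propargylic monoalkyl diazene from 13 | N=NCC#C/C=C/[C@@](C)(CO[Si](c1ccccc1)(c1ccccc1)C(C)(C)C)CCC/C(C)=C/C(=O)OC | intermediate (not isolated)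
15 | methyl (2E,7S,8E)-3,7-dimethyl-7-[(tert-butyldiphenylsilyloxy)methyl]dodeca-2,8,10,11-tetraenoate (vinylallene (E)-enoate) | C=C=C/C=C/[C@@](C)(CO[Si](c1ccccc1)(c1ccccc1)C(C)(C)C)CCC/C(C)=C/C(=O)OC | intermediate
16 | methyl 18-(tert-butyldiphenylsilyloxy)-12,13,14,15,16-pentanor-ent-labda-6,8(17)-dien-11-oate | C=C1C=C[C@@H]2[C@@](C)(CO[Si](c3ccccc3)(c3ccccc3)C(C)(C)C)CCC[C@@]2(C)[C@@H]1C(=O)OC | intermediate
17 | 18-(tert-butyldiphenylsilyloxy)-12,13,14,15,16-pentanor-ent-labda-6,8(17)-dien-11-ol | C=C1C=C[C@@H]2[C@@](C)(CO[Si](c3ccccc3)(c3ccccc3)C(C)(C)C)CCC[C@@]2(C)[C@@H]1CO | intermediate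
18 | 11-triflate of 17 | C=C1C=C[C@@H]2[C@@](C)(CO[Si](c3ccccc3)(c3ccccc3)C(C)(C)C)CCC[C@@]2(C)[C@@H]1COS(=O)(=O)C(F)(F)F | intermediate
19 | 1-(trimethylsilyl)propyne | CC#C[Si](C)(C)C | starting material
20 | 3-lithio-1-(trimethylsilyl)propyne | [Li]CC#C[Si](C)(C)C | intermediate (not isolated)
21 | 18-(tert-butyldiphenylsilyloxy)-14-(trimethylsilyl)-15,16-dinor-ent-labda-6,8(17)-dien-13-yne | C=C1C=C[C@@H]2[C@@](C)(CO[Si](c3ccccc3)(c3ccccc3)C(C)(C)C)CCC[C@@]2(C)[C@@H]1CCC#C[Si](C)(C)C | intermediate
22 | 18-(tert-butyldiphenylsilyloxy)-15,16-dinor-ent-labda-6,8(17)-dien-13-yne | C=C1C=C[C@@H]2[C@@](C)(CO[Si](c3ccccc3)(c3ccccc3)C(C)(C)C)CCC[C@@]2(C)[C@@H]1CCC#C | intermediate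
23 | alkenyldimethylalane from 22 (Al on C14, CH3 on C13, E) | C=C1C=C[C@@H]2[C@@](C)(CO[Si](c3ccccc3)(c3ccccc3)C(C)(C)C)CCC[C@@]2(C)[C@@H]1CC/C(C)=C/[Al](C)C | intermediate (not isolated)
24 | methyl (13E)-18-(tert-butyldiphenylsilyloxy)-ent-labda-6,8(17),13-trien-15-oate | C=C1C=C[C@@H]2[C@@](C)(CO[Si](c3ccccc3)(c3ccccc3)C(C)(C)C)CCC[C@@]2(C)[C@@H]1CC/C(C)=C/C(=O)OC | intermediate
25 | methyl (13E)-18-hydroxy-ent-labda-6,8(17),13-trien-15-oate | C=C1C=C[C@@H]2[C@@](C)(CO)CCC[C@@]2(C)[C@@H]1CC/C(C)=C/C(=O)OC | intermediate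
26 | methyl (13E)-18-acetoxy-ent-labda-6,8(17),13-trien-15-oate, (4S,5S,9R,10S) | C=C1C=C[C@@H]2[C@@](C)(COC(C)=O)CCC[C@@]2(C)[C@@H]1CC/C(C)=C/C(=O)OC | target

**Step count and risks**

Total step count: 16. Longest linear sequence: 16 steps (from 1; compounds 11 and 19 are purchased).

Steps most likely to fail:

1. Step 9 (key cycloaddition). The bond C5–C10 joins a neopentyl diene terminus to a fully substituted alkene carbon, so ring closure may be slower than thermal self-reaction (intermolecular [4+2] oligomerisation) of the vinylallene. At the temperature then needed, the preference for the endo-ester (trans-fused) mode and for the chair with the silyloxymethyl group equatorial may erode, giving cis-fused and C4-mismatched adducts. Fallback: the dienophile is made more electron-poor and the cyclisation is run cold under Lewis-acid control. Setting out from 15, i-Bu2AlH (CH2Cl2, −78 °C) gives the allylic alcohol (2E,7S,8E)-3,7-dimethyl-7-[(tert-butyldiphenylsilyloxy)methyl]dodeca-2,8,10,11-tetraen-1-ol F1. MnO2 (CH2Cl2, rt) gives the corresponding (E)-enal F2. Me2AlCl (CH2Cl2, −78 → −40 °C) promotes the intramolecular Diels–Alder reaction of the Lewis-acid-bound enal, a known mode for trienals that strongly favours the endo (trans-fused) adduct, giving the ring-B 11-aldehyde F3. NaBH4 (MeOH, 0 °C) on the crude aldehyde returns to the route at 17; step 10 falls away.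

2. Step 12 (C11–C12 bond). Displacement at the β-branched C11 may be slow, and the strongly basic propargylic lithium reagent may instead remove the allylic C9 hydrogen, losing triflate by E2 toward an exocyclic C9=C11 triene. Fallback: a softer carbon nucleophile is used and the enoate is built without an alkyne. Setting out from 18, the dianion of methyl acetoacetate (NaH, then n-BuLi, THF, 0 °C; then 18, −78 → 0 °C) is alkylated at its terminal carbon to give the β-keto ester methyl 13-oxo-18-(tert-butyldiphenylsilyloxy)-16-nor-ent-labda-6,8(17)-dien-15-oate F4. NaH and ClP(O)(OEt)2 (Et2O, 0 °C) give the (Z)-enol diethyl phosphate F5. Me2CuLi (Et2O, −78 → −45 °C) replaces the phosphate by methyl with retention and returns to the route at 24; steps 13 and 14 fall away.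

3. Step 8 (allene formation). The Mitsunobu displacement on the conjugated enynol may be incomplete, or the diazene and the vinylallene may be lost to side reactions before isolation. Fallback: the allene is made by homologation of a terminal enyne. Setting out from 10, Sonogashira coupling with ethynyltrimethylsilane (PdCl2(PPh3)2, CuI, Et3N, THF, rt) gives the silyl enyne methyl (2E,7S,8E)-3,7-dimethyl-7-[(tert-butyldiphenylsilyloxy)methyl]-11-(trimethylsilyl)undeca-2,8-dien-10-ynoate F6. K2CO3 in MeOH gives the terminal enyne F7. Crabbé homologation (CuI, (CH2O)n, dicyclohexylamine, dioxane, reflux) returns to the route at 15. If cycloaddition already sets in at that temperature, the crude mixture is taken straight into the conditions of step 9.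

**Further compounds**

F1 | step 9 | (2E,7S,8E)-3,7-dimethyl-7-[(tert-butyldiphenylsilyloxy)methyl]dodeca-2,8,10,11-tetraen-1-ol | C=C=C/C=C/[C@@](C)(CO[Si](c1ccccc1)(c1ccccc1)C(C)(C)C)CCC/C(C)=C/CO
F2 | step 9 | (2E,7S,8E)-3,7-dimethyl-7-[(tert-butyldiphenylsilyloxy)methyl]dodeca-2,8,10,11-tetraenal | C=C=C/C=C/[C@@](C)(CO[Si](c1ccccc1)(c1ccccc1)C(C)(C)C)CCC/C(C)=C/C=O
F3 | step 9 | 18-(tert-butyldiphenylsilyloxy)-12,13,14,15,16-pentanor-ent-labda-6,8(17)-dien-11-al | C=C1C=C[C@@H]2[C@@](C)(CO[Si](c3ccccc3)(c3ccccc3)C(C)(C)C)CCC[C@@]2(C)[C@@H]1C=O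
F4 | step 12 | methyl 13-oxo-18-(tert-butyldiphenylsilyloxy)-16-nor-ent-labda-6,8(17)-dien-15-oate | C=C1C=C[C@@H]2[C@@](C)(CO[Si](c3ccccc3)(c3ccccc3)C(C)(C)C)CCC[C@@]2(C)[C@@H]1CCC(=O)CC(=O)OC
F5 | step 12 | methyl (13Z)-13-(diethoxyphosphoryloxy)-18-(tert-butyldiphenylsilyloxy)-16-nor-ent-labda-6,8(17),13-trien-15-oate | C=C1C=C[C@@H]2[C@@](C)(CO[Si](c3ccccc3)(c3ccccc3)C(C)(C)C)CCC[C@@]2(C)[C@@H]1CC/C(OP(=O)(OCC)OCC)=C/C(=O)OC
F6 | step 8 | methyl (2E,7S,8E)-3,7-dimethyl-7-[(tert-butyldiphenylsilyloxy)methyl]-11-(trimethylsilyl)undeca-2,8-dien-10-ynoate | C[Si](C)(C)C#C/C=C/[C@@](C)(CO[Si](c1ccccc1)(c1ccccc1)C(C)(C)C)CCC/C(C)=C/C(=O)OC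
F7 | step 8 | methyl (2E,7S,8E)-3,7-dimethyl-7-[(tert-butyldiphenylsilyloxy)methyl]undeca-2,8-dien-10-ynoate | C#C/C=C/[C@@](C)(CO[Si](c1ccccc1)(c1ccccc1)C(C)(C)C)CCC/C(C)=C/C(=O)OC
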